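**Strategy.** The spiro-oxolane (O, C9, C11, C12, C13; labdane numbering) is disconnected at C12–C13 and O–C9, which reveals the C13 carbonyl of a 2-oxobutanoate and a C9(H)–CH=CH2 unit on a cis-fused decalin built from (R)-carvone. In one operation a SnCl4-promoted carbonyl-ene addition joins C12 to C13 and the C9=C11 alkene so formed is captured at C9 by the new C13 oxygen, a formal [3+2] annulation. The step exploits the tertiary allylic C9–H, the cation-stabilising, fully substituted C9 and the α-oxygenated lactone carbon C13 as a latent ketone; an 8-phenylmenthyl ester controls C13 and is expelled on lactonisation.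

Key step: step 11

Remark: labdane numbering is used throughout; the SMILES is read literally as (5S,6S,8R,9R,10R,13R), a cis-fused decalin in which H-5, the 6-acetoxy group, the C8 methyl, the C9–O bond and the C10 methyl all lie on one face (C11 on the other).

**Route**

Step 1
Reactants: 1 (R)-(−)-carvone; 2 4-iodobut-1-ene
Product: 3 6-(but-3-enyl)carvone (butenyl mainly trans to isopropenyl)
Conditions: LiN(iPr)2, THF, −78 °C; then 2, DMPU, −78 → 0 °C
Reagents that add atoms: none
Why: Kinetic α′-deprotonation gives the cross-conjugated lithium enolate, which is alkylated by the primary iodide (enolate alkylation) to bring in C1–C3 of ring A; the new centre is re-enolised in step 2, so its configuration does not matter.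

Step 2
Reactants: 3 6-(but-3-enyl)carvone
Product: 4 6-(but-3-enyl)-6-methylcarvone (methyl trans and butenyl cis to isopropenyl)
Conditions: LiN(iPr)2, THF, −78 °C; then MeI, −78 → 0 °C
Reagents that add atoms: iodomethane CI
Why: In the tetrasubstituted enolate the C5 isopropenyl group sits pseudoaxial to avoid allylic strain, so iodomethane should enter on the opposite face (enolate alkylation) and fix the quaternary C10 with its methyl trans to isopropenyl.

Step 3
Reactants: 4 6-(but-3-enyl)-6-methylcarvone
Product: 5 cis-fused bicyclic dienone (ring A closed with a C3=C4 bond)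
Conditions: second-generation Grubbs catalyst (5 mol%), CH2Cl2, 40 °C
Reagents that add atoms: none
Why: Ring-closing metathesis between the terminal vinyl group and the isopropenyl group, which are cis on adjacent carbons, should close ring A as a trisubstituted cyclohexene while the conjugated enone alkene stays inert, so the cis ring fusion follows from the two centres already set.

Step 4
Reactants: 5 cis-fused bicyclic dienone
Product: 7 gem-dimethyl enone, via sulfonylhydrazide adduct 6 (not isolated)
Conditions: Fe(acac)3 (30 mol%), PhSiH3, CH2=N–NHSO2Me, THF/MeOH, rt; then Et3N, MeOH, 60 °C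
Reagents that add atoms: formaldehyde N-(methylsulfonyl)hydrazone C=NNS(C)(=O)=O
Why: Hydrogen atom transfer from an iron hydride to the electron-rich trisubstituted alkene gives the tertiary C4 radical, which adds to the hydrazone carbon and is then reduced off with loss of N2 and sulfinate (alkene hydromethylation), so the gem-dimethyl carbon forms with no new stereocentre and no cation that could scramble C5.

Step 5
Reactants: 7 gem-dimethyl enone
Product: 10 6-hydroxy enone (hydroxyl syn to H-5), via silyl dienol ether 8 (not isolated), via silyloxy epoxide 9 (not isolated)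
Conditions: TBSOTf, Et3N, CH2Cl2, 0 °C; then dimethyldioxirane, acetone, −40 °C; then 1 M HCl, THF, 0 °C
Reagents that add atoms: dimethyldioxirane CC1(C)OO1; tert-butyldimethylsilyl trifluoromethanesulfonate CC(C)(C)[Si](C)(C)OS(=O)(=O)C(F)(F)F (silicon stays only in 8 and 9)
Why: Because C10 is quaternary only γ-deprotonation is possible, and the oxidant should epoxidise the distal, unhindered C6=C7 bond of the linear dienol ether on the convex face opposite the C4 quaternary carbon, the epoxide then opening to the γ-hydroxy enone (vinylogous Rubottom oxidation).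

Step 6
Reactants: 10 6-hydroxy enone
Product: 12 hydroxy ketone (C8 methyl syn to the C10 methyl), via C8-epimeric ketone 11 (not isolated)
Conditions: H2 (1 atm), [Ir(cod)(PCy3)(py)]PF6 (5 mol%), CH2Cl2, rt; then NaOMe (0.2 equiv), MeOH, rt
Reagents that add atoms: none
Why: Hydroxyl-directed homogeneous hydrogenation should saturate C7=C8 without allylic C–O hydrogenolysis, and methoxide then epimerises C8 through the enolate to the isomer with an equatorial methyl, since the other epimer would place that methyl 1,3-diaxial to C1.

Step 7
Reactants: 12 hydroxy ketone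
Product: 14 hydroxy aldehyde (formyl mainly equatorial), via methyl enol ether 13 (not isolated)
Conditions: MeOCH2PPh3Cl, KN(SiMe3)2, toluene, 0 → 90 °C; then 2 M HCl, THF, rt
Reagents that add atoms: (methoxymethyl)triphenylphosphonium chloride COC[P+](c1ccccc1)(c1ccccc1)c1ccccc1.[Cl-]; water O
Why: Wittig methoxymethylenation of the ketone (the C6 alkoxide is carried along by excess base) followed by acid hydrolysis of the enol ether should give the one-carbon homologated aldehyde, whose C9 configuration is erased again in step 11.

Step 8
Reactants: 14 hydroxy aldehyde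
Product: 16 9-vinyl acetate, via 9-vinyl alcohol 15 (not isolated)
Conditions: Ph3PCH3Br, KN(SiMe3)2, THF, 0 °C → rt; then Ac2O, DMAP, 0 °C → rt
Reagents that add atoms: methyltriphenylphosphonium bromide C[P+](c1ccccc1)(c1ccccc1)c1ccccc1.[Br-]; acetic anhydride CC(=O)OC(C)=O
Why: Wittig methylenation turns the aldehyde into the vinyl group and the C6 potassium alkoxide present in the same flask is then acetylated, with no stereocentre touched.

Step 9
Reactants: 17 (−)-8-phenylmenthol; 18 oxalyl chloride; 19 tert-butyl vinyl ether
Product: 21 (E)-4-tert-butoxy-2-oxobut-3-enoate of 17, via chlorooxoacetate 20 (not isolated)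
Conditions: 18 (3 equiv), CH2Cl2, 0 °C → rt, then evaporation; 19, pyridine, CH2Cl2, 0 °C → rt
Reagents that add atoms: none
Why: Oxalyl chloride monoacylates the secondary alcohol and the resulting 2-oxo acid chloride C-acylates the enol ether with loss of HCl to pyridine (acylation of an enol ether), which should give the E β-alkoxy enone.

Step 10
Reactants: 21 enone ester
Product: 22 8-phenylmenthyl 4-tert-butoxy-2-oxobutanoate
Conditions: H2 (1 atm), 10% Pd/C, EtOAc, rt
Reagents that add atoms: none
Why: Heterogeneous hydrogenation should saturate the enol ether double bond while the 2-oxo ester carbonyl and the tert-butyl ether are left untouched under these mild conditions.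

Step 11
Reactants: 16 9-vinyl acetate; 22 8-phenylmenthyl 4-tert-butoxy-2-oxobutanoate
Product: 24 spiro-oxolane ester, via ene adduct 23 (not isolated)
Conditions: SnCl4 (1.5 equiv), CH2Cl2, −78 → −20 °C
Reagents that add atoms: none
Why: Proposed new method: SnCl4 chelates the two carbonyl groups of 22 and the terminal alkene carbon C12 of 16 adds to the ketone carbon C13 in a carbonyl-ene process in which the tertiary allylic C9–H is transferred, giving the tin alkoxide of 23 with a trisubstituted C9=C11 bond; the acid present then protonates C11 and the C13 oxygen captures the tertiary C9 cation, so that the net change is a formal [3+2] annulation of a vinyl group with a ketone by way of a 1,2-relocation of hydrogen. The closest known reaction types are the SnCl4-promoted ene reaction of 8-phenylmenthyl 2-oxo esters with 1-alkenes, the [3+2] annulation of allylsilanes with 2-oxo esters (1,2-silyl instead of hydrogen shift) and the acid-mediated cyclisation of γ,δ-unsaturated tertiary alcohols to 2,2-disubstituted oxolanes, which have not been run as one operation on an unactivated vinyl group. The oxolane closes by a cationic 5-endo (Markovnikov) C–O bond formation at C9, whereas the competing closure by the ester carbonyl would need a six-membered ring and loss of the auxiliary. C13 is controlled by the auxiliary, whose phenyl group stacks over one face of the s-cis chelated dicarbonyl so that C12 arrives on the open si face (13R); C9 is controlled by the substrate, because the oxygen enters axially on the convex face of the cis-fused decalin, anti to the axial C1 methylene of ring A, which is also the epimer that keeps the bulkier C11 equatorial. The step needs attack at C13 by a hindered monosubstituted alkene without enolisation of 22, and ring closure that outruns hydride shift from C8 and methyl shift from C10; the exposed terminal CH2, the low temperature and the oxygen held four bonds from C9 should secure both.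

Step 12
Reactants: 24 spiro-oxolane ester
Product: 26 target, via hydroxy ester 25 (not isolated)
Conditions: p-TsOH·H2O (0.3 equiv), toluene, 70 °C
Reagents that add atoms: none
Why: Acid should cleave the primary tert-butyl ether by loss of isobutene and the freed hydroxyl then closes the γ-lactone on the ester (lactonisation, helped by the quaternary α-carbon) with release of the auxiliary, while the oxolane oxygen is deactivated towards ionisation by the adjacent carbonyl.

**Compound list**

1 | (R)-(−)-carvone, (5R)-2-methyl-5-(prop-1-en-2-yl)cyclohex-2-en-1-one | C1C=C(C)C(=O)C[C@@H]1C(C)=C | starting material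
2 | 4-iodobut-1-ene | C=CCCI | starting material
3 | 6-(but-3-en-1-yl)carvone, main epimer with butenyl trans to isopropenyl (centre re-enolised in step 2) | C1C=C(C)C(=O)[C@@H](CCC=C)[C@@H]1C(C)=C | intermediate
4 | 6-(but-3-en-1-yl)-6-methylcarvone, methyl trans and butenyl cis to the isopropenyl group | C1C=C(C)C(=O)[C@](C)(CCC=C)[C@@H]1C(C)=C | intermediate
5 | cis-fused 2,5,8a-trimethyl-4a,7,8,8a-tetrahydronaphthalen-1(4H)-one (labdane numbering: 3,7-dien-9-one, H-5 syn to the C10 methyl) | C1C=C(C)C(=O)[C@]2(C)CCC=C(C)[C@H]12 | intermediate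
6 | C4 (methylsulfonylhydrazino)methyl adduct of 5 (C4 epimers, not isolated) | C1C=C(C)C(=O)[C@]2(C)CCCC(C)(CNNS(C)(=O)=O)[C@H]12 | intermediate
7 | (4aS,8aR)-2,5,5,8a-tetramethyl-4a,5,6,7,8,8a-hexahydronaphthalen-1(4H)-one (cis-fused 7-en-9-one) | C1C=C(C)C(=O)[C@]2(C)CCCC(C)(C)[C@H]12 | intermediate
8 | tert-butyldimethylsilyl dienol ether of 7 (6,8-diene, 9-silyloxy; not isolated) | C1=CC(C)=C(O[Si](C)(C)C(C)(C)C)[C@]2(C)CCCC(C)(C)[C@H]12 | intermediate
9 | 6,7-epoxide of 8, oxygen on the face of H-5 and the C10 methyl (not isolated) | O1[C@H]2[C@@H]1C(C)=C(O[Si](C)(C)C(C)(C)C)[C@]3(C)CCCC(C)(C)[C@H]23 | intermediate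
10 | (4S,4aS,8aR)-4-hydroxy-2,5,5,8a-tetramethyl-4a,5,6,7,8,8a-hexahydronaphthalen-1(4H)-one (6-hydroxy-7-en-9-one, OH syn to H-5) | O[C@H]1C=C(C)C(=O)[C@]2(C)CCCC(C)(C)[C@H]12 | intermediate
11 | C8 epimer of 12 (C8 methyl anti to the C10 methyl; not isolated) | O[C@H]1C[C@H](C)C(=O)[C@]2(C)CCCC(C)(C)[C@H]12 | intermediate
12 | (2R,4S,4aS,8aR)-4-hydroxy-2,5,5,8a-tetramethyloctahydronaphthalen-1(2H)-one (6-OH, 8-CH3, H-5 and C10-CH3 on one face) | O[C@H]1C[C@@H](C)C(=O)[C@]2(C)CCCC(C)(C)[C@H]12 | intermediate
13 | 9-(methoxymethylidene) enol ether of 12 (E/Z mixture, not isolated) | O[C@H]1C[C@@H](C)C(=COC)[C@]2(C)CCCC(C)(C)[C@H]12 | intermediate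
14 | 4-hydroxy-2,5,5,8a-tetramethyldecahydronaphthalene-1-carbaldehyde, ring centres as in 12, formyl at C9 mainly equatorial | O[C@H]1C[C@@H](C)[C@H](C=O)[C@]2(C)CCCC(C)(C)[C@H]12 | intermediate
15 | 4-ethenyl-3,4a,8,8-tetramethyldecahydronaphthalen-1-ol, ring centres as in 12 (not isolated) | O[C@H]1C[C@@H](C)[C@H](C=C)[C@]2(C)CCCC(C)(C)[C@H]12 | intermediate
16 | 4-ethenyl-3,4a,8,8-tetramethyldecahydronaphthalen-1-yl acetate (6-acetoxy-9-vinyl decalin) | CC(=O)O[C@H]1C[C@@H](C)[C@H](C=C)[C@]2(C)CCCC(C)(C)[C@H]12 | intermediate
17 | (−)-8-phenylmenthol, (1R,2S,5R)-5-methyl-2-(2-phenylpropan-2-yl)cyclohexan-1-ol | O[C@@H]1C[C@H](C)CC[C@H]1C(C)(C)c1ccccc1 | starting material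
18 | oxalyl chloride | O=C(Cl)C(Cl)=O | starting material
19 | tert-butyl vinyl ether | C=COC(C)(C)C | starting material
20 | (1R,2S,5R)-8-phenylmenthyl chlorooxoacetate (not isolated) | O=C(Cl)C(=O)O[C@@H]1C[C@H](C)CC[C@H]1C(C)(C)c1ccccc1 | intermediate
21 | (1R,2S,5R)-8-phenylmenthyl (E)-4-tert-butoxy-2-oxobut-3-enoate | CC(C)(C)O/C=C/C(=O)C(=O)O[C@@H]1C[C@H](C)CC[C@H]1C(C)(C)c1ccccc1 | intermediate
22 | (1R,2S,5R)-8-phenylmenthyl 4-tert-butoxy-2-oxobutanoate | CC(C)(C)OCCC(=O)C(=O)O[C@@H]1C[C@H](C)CC[C@H]1C(C)(C)c1ccccc1 | intermediate
23 | ene adduct: 13-hydroxy ester with a C9=C11 double bond, C13 as in the target (not isolated) | CC(=O)O[C@H]1C[C@@H](C)C(=CC[C@](O)(C(=O)O[C@@H]3C[C@H](C)CC[C@H]3C(C)(C)c3ccccc3)CCOC(C)(C)C)[C@]2(C)CCCC(C)(C)[C@H]12 | intermediate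
24 | 9,13-epoxide (spiro-oxolane) carrying at C13 the 8-phenylmenthyl ester and a 2-tert-butoxyethyl group | CC(=O)O[C@H]1C[C@@H](C)[C@]2(CC[C@](C(=O)O[C@@H]3C[C@H](C)CC[C@H]3C(C)(C)c3ccccc3)(CCOC(C)(C)C)O2)[C@]2(C)CCCC(C)(C)[C@H]12 | intermediate
25 | 15-hydroxy ester from 24 after loss of the tert-butyl group (not isolated) | CC(=O)O[C@H]1C[C@@H](C)[C@]2(CC[C@](C(=O)O[C@@H]3C[C@H](C)CC[C@H]3C(C)(C)c3ccccc3)(CCO)O2)[C@]2(C)CCCC(C)(C)[C@H]12 | intermediate
26 | CNP0081177.1, (5S,6S,8R,9R,10R,13R)-6-acetoxy-9,13-epoxylabdan-16,15-olide | CC(=O)O[C@H]1C[C@@H](C)[C@]2(CC[C@]3(CCOC3=O)O2)[C@]2(C)CCCC(C)(C)[C@H]12 | target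

**Step count and risks**

Total step count: 12. Longest linear sequence: 10 steps (steps 1–8, 11 and 12; steps 9 and 10 form the side branch).

Steps most likely to fail:

1. Step 11. The hindered monosubstituted alkene may add to the ketone too slowly, so that enolisation of 22 with loss of tert-butanol takes over. The C9 cation may also undergo hydride shift from C8 or methyl shift from C10 before the ring closes. The fallback uses known chemistry, sets out from hydroxy ketone 12 and returns at target 26. Ethynylmagnesium bromide (CeCl3, THF) should add to the C9 ketone to give the 9-ethynyl-6,9-diol F1, whose C9 configuration is lost later. Its magnesium acetylide (n-BuLi, 3 equiv, then MgBr2·OEt2, −78 °C) should add to the chelated ketone of 22 from the same open face to give the alkynyl triol ester F2. Hydrogenation (H2, 10% Pd/C, EtOAc) should give the saturated triol ester F3. p-TsOH·H2O in toluene at 70 °C should ionise the tertiary C9 alcohol, close the oxolane through the C13 hydroxyl, cleave the tert-butyl ether and lactonise to the 6-hydroxy spirolactone F4. Ac2O with DMAP then gives 26.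

2. Step 7. The bulky ylide may enolise the doubly flanked C9 ketone instead of adding to it, so that no olefination takes place. The fallback sets out from 12 and returns at aldehyde 14. Corey–Chaykovsky methylenation with dimethylsulfonium methylide (Me3SI, KN(SiMe3)2, THF/DMSO) should give the spiro-epoxide F5 by axial attack on the convex face. MgBr2·OEt2 in CH2Cl2 should then open it at C9 with a 1,2-hydride shift (Meinwald rearrangement) to 14.

3. Step 5. The oxidant may attack the more electron-rich C8=C9 enol ether bond (hydroxylation at C8) or the wrong face of C6=C7. The fallback sets out from enone 7 and returns at hydroxy enone 10. KOtBu in tBuOH followed by kinetic protonation with aqueous AcOH should deconjugate to the β,γ-unsaturated ketone F6. mCPBA with NaHCO3 should epoxidise the isolated C6=C7 bond on the convex face to give the epoxy ketone F7. DBU should then open the epoxide by β-elimination from the C8 enolate to give 10.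

**Further compounds**

F1 | step 11 | 9-ethynyl-6,9-diol (C9 shown as the expected adduct, inconsequential) | O[C@H]1C[C@@H](C)[C@@](O)(C#C)[C@]2(C)CCCC(C)(C)[C@H]12
F2 | step 11 | alkynyl triol ester (acetylide adduct of 22) | O[C@H]1C[C@@H](C)[C@@](O)(C#C[C@](O)(C(=O)O[C@@H]3C[C@H](C)CC[C@H]3C(C)(C)c3ccccc3)CCOC(C)(C)C)[C@]2(C)CCCC(C)(C)[C@H]12
F3 | step 11 | saturated triol ester | O[C@H]1C[C@@H](C)[C@@](O)(CC[C@](O)(C(=O)O[C@@H]3C[C@H](C)CC[C@H]3C(C)(C)c3ccccc3)CCOC(C)(C)C)[C@]2(C)CCCC(C)(C)[C@H]12
F4 | step 11 | 6-hydroxy spirolactone (deacetyl target) | O[C@H]1C[C@@H](C)[C@]2(CC[C@]3(CCOC3=O)O2)[C@]2(C)CCCC(C)(C)[C@H]12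
F5 | step 7 | spiro-epoxide at C9 (methylene on the convex face) | O[C@H]1C[C@@H](C)[C@@]3(CO3)[C@]2(C)CCCC(C)(C)[C@H]12
F6 | step 5 | β,γ-unsaturated ketone with a C6=C7 bond (C8 epimers) | C1=CC(C)C(=O)[C@]2(C)CCCC(C)(C)[C@H]12
F7 | step 5 | 6,7-epoxy ketone, oxygen on the convex face (C8 epimers) | O1[C@H]2[C@@H]1C(C)C(=O)[C@]3(C)CCCC(C)(C)[C@H]23
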